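Ring C of the flavanone half is read as a benzo-fused dihydropyranone and cut at C2–C3 and O1–C8a, leading back to an aryl aldehyde and the enol silane of a 2-fluoro-4,6-bis(benzyloxy)acetophenone. In one flask a catalytic asymmetric Mukaiyama aldol addition sets C2, and a fluoride-relayed SNAr of the aldolate oxygen at C8a, which the ortho C4 carbonyl on ring A activates, closes ring C with loss of Me3SiF. Since C2 has the same spatial arrangement in both halves, the resulting (S)-3'-bromoflavanone serves twice: trans C3 hydroxylation gives the dihydroflavonol half, borylation the other, and a Suzuki coupling forms the C3'–C3''' biaryl bond.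

Key step: step 5

Remark 1: the C3'–C3''' axis carries only two ortho substituents (the two hydroxyl groups) and is taken as freely rotating, so no axial configuration has to be controlled.
Remark 2: it is assumed that the oxazaborolidinone from N-tosyl-(S)-tryptophan directs addition to the Re face of an aromatic aldehyde, so step 5 uses the catalyst from N-tosyl-(R)-tryptophan to reach the Si face of aldehyde 2; should circular dichroism of 8 indicate the opposite sense of induction, the catalyst from N-tosyl-(S)-tryptophan would be used instead.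

Step 1
Reactants: 1 3-bromo-4-hydroxybenzaldehyde
Product: 2 4-(benzyloxy)-3-bromobenzaldehyde
Conditions: BnBr, K2CO3, DMF, rt
Reagents that add atoms: benzyl bromide, BrCc1ccccc1
Why: Williamson ether synthesis, in which the acidic para-formyl phenoxide displaces bromide from the benzylic carbon by SN2 while the aldehyde and the aryl bromide are left alone.

Step 2
Reactants: 3 5-fluorobenzene-1,3-diol (5-fluororesorcinol)
Product: 4 1-(2-fluoro-4,6-dihydroxyphenyl)ethan-1-one
Conditions: AcOH, ZnCl2, 120 °C
Reagents that add atoms: acetic acid, CC(=O)O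
Why: Nencki-type Friedel–Crafts acylation, which should go to the ring position para to one hydroxyl and ortho to the other (the carbon next to fluorine), as in the acetylation of resorcinol and orcinol, the ketone being held as its chelate with the ortho hydroxyl.

Step 3
Reactants: 4 1-(2-fluoro-4,6-dihydroxyphenyl)ethan-1-one
Product: 5 1-[2,4-bis(benzyloxy)-6-fluorophenyl]ethan-1-one
Conditions: BnBr (2.4 equiv), K2CO3, DMF, 70 °C
Reagents that add atoms: benzyl bromide, BrCc1ccccc1
Why: Double Williamson etherification, in which warming is needed for the chelated ortho hydroxyl and the carbonate is too weak a nucleophile to displace the aryl fluoride.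

Step 4
Reactants: 5 1-[2,4-bis(benzyloxy)-6-fluorophenyl]ethan-1-one
Product: 6 {1-[2,4-bis(benzyloxy)-6-fluorophenyl]ethenyl}oxy(trimethyl)silane (enol silane of 5)
Conditions: TMSOTf, Et3N, CH2Cl2, 0 °C
Reagents that add atoms: trimethylsilyl trifluoromethanesulfonate, C[Si](C)(C)OS(=O)(=O)C(F)(F)F
Why: Soft enolisation of the methyl ketone, in which O-silylation acidifies the only α-position and the amine removes the proton to give the terminal enol silane.

Step 5
Reactants: 2 4-(benzyloxy)-3-bromobenzaldehyde; 6 {1-[2,4-bis(benzyloxy)-6-fluorophenyl]ethenyl}oxy(trimethyl)silane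
Product: 8 (2S)-5,7-bis(benzyloxy)-2-[4-(benzyloxy)-3-bromophenyl]chroman-4-one, via silyl aldol 7 (not isolated)
Conditions: B-butyl oxazaborolidinone from N-tosyl-(R)-tryptophan and n-BuB(OH)2 (20 mol%), EtCN, −78 °C; then n-Bu4N[Ph3SiF2] (50 mol%), THF, −40 °C to rt; AcOH quench; recrystallisation
Reagents that add atoms: none
Why: The chiral boron Lewis acid binds aldehyde 2 and enol silane 6 adds through an open Mukaiyama transition state, the silyl group passing to the aldolate oxygen to give 7; fluoride then frees the alkoxide, which attacks C8a, forms a Meisenheimer intermediate stabilised by the C4 carbonyl and expels fluoride, which in turn desilylates the next molecule of 7, so that the net change is a [4+2] annulation with loss of Me3SiF. The closest known reaction types are the catalytic asymmetric Mukaiyama aldol addition of aryl methyl ketone enol silanes to aromatic aldehydes and the fluoride-promoted SNAr etherification of silyl ethers with 2-fluoroaryl ketones, joined here as a benzo analogue of the siloxydiene–aldehyde cyclocondensation in which the aryl C–F bond stands in for the alkoxy leaving group. Ring C closes by intramolecular addition–elimination at C8a, a favoured 6-endo-trig attack on the vinylogous acyl fluoride C8a=C4a–C4=O. The only new stereocentre, C2, is set as S by the catalyst through Si-face addition to the aldehyde and is not touched afterwards, because the ring closure forms the O1–C8a bond and leaves the C2–O1 bond intact. The step needs SNAr to outrun retro-aldol cleavage and E1cB loss of silanolate, which the silyl cap on oxygen up to the fluoride stage, the low temperature, the low standing concentration of naked alkoxide in the relay and the ortho-acyl activation of the single C–F bond should secure; the tether lets the oxygen reach C8a only.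

Step 6
Reactants: 8 (2S)-5,7-bis(benzyloxy)-2-[4-(benzyloxy)-3-bromophenyl]chroman-4-one
Product: 9 (2S)-5,7-bis(benzyloxy)-2-[4-(benzyloxy)-3-bromophenyl]-4-[(trimethylsilyl)oxy]-2H-chromene
Conditions: TMSOTf, Et3N, CH2Cl2, −20 to 0 °C
Reagents that add atoms: trimethylsilyl trifluoromethanesulfonate, C[Si](C)(C)OS(=O)(=O)C(F)(F)F
Why: Soft enolisation goes through the O-silyl oxocarbenium ion and not through a free enolate, so that E1cB opening of ring C, which would racemise C2, is avoided.

Step 7
Reactants: 9 (2S)-5,7-bis(benzyloxy)-2-[4-(benzyloxy)-3-bromophenyl]-4-[(trimethylsilyl)oxy]-2H-chromene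
Product: 11 (2R,3R)-5,7-bis(benzyloxy)-2-[4-(benzyloxy)-3-bromophenyl]-3-hydroxychroman-4-one, via silyloxy epoxide 10 (not isolated)
Conditions: DMDO, acetone/CH2Cl2, −40 °C; then citric acid, MeOH, 0 °C
Reagents that add atoms: dimethyldioxirane, CC1(C)OO1
Why: Rubottom oxidation: DMDO epoxidises the electron-rich enol ether on the face anti to the C2 aryl group, and acid methanolysis opens silyloxy epoxide 10 at C4 with the C3–O bond intact, so that the new C3 stereocentre is R and trans to the aryl group under substrate control.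

Step 8
Reactants: 8 (2S)-5,7-bis(benzyloxy)-2-[4-(benzyloxy)-3-bromophenyl]chroman-4-one
Product: 12 (2S)-5,7-bis(benzyloxy)-2-[4-(benzyloxy)-3-(4,4,5,5-tetramethyl-1,3,2-dioxaborolan-2-yl)phenyl]chroman-4-one
Conditions: B2pin2, Pd(dppf)Cl2 (3 mol%), KOAc, 1,4-dioxane, 80 °C
Reagents that add atoms: bis(pinacolato)diboron, CC1(C)OB(OC1(C)C)B1OC(C)(C)C(C)(C)O1
Why: Miyaura borylation of the aryl bromide, in which acetate is basic enough to assist transmetalation but too weak to enolise the chromanone and open ring C.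

Step 9
Reactants: 12 (2S)-5,7-bis(benzyloxy)-2-[4-(benzyloxy)-3-(4,4,5,5-tetramethyl-1,3,2-dioxaborolan-2-yl)phenyl]chroman-4-one; 11 (2R,3R)-5,7-bis(benzyloxy)-2-[4-(benzyloxy)-3-bromophenyl]-3-hydroxychroman-4-one
Product: 13 hexa-O-benzyl ether of the target (benzyl on O5, O7 and O4' of both halves, 3-OH free, 2S in the flavanone half and 2R,3R in the dihydroflavonol half)
Conditions: Pd(OAc)2 (5 mol%), SPhos (10 mol%), K3PO4, toluene/H2O, 40 °C
Reagents that add atoms: none
Why: Suzuki–Miyaura cross-coupling, in which the bulky electron-rich biaryl phosphine lets two ortho-alkoxy partners couple at a temperature and phosphate basicity that should leave C2 of both halves and the α-ketol untouched, no new stereocentre being formed.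

Step 10
Reactants: 13 hexa-O-benzyl ether of the target
Product: 14 target, (2R,3R)-2-{6,6'-dihydroxy-3'-[(2S)-5,7-dihydroxy-4-oxochroman-2-yl]biphenyl-3-yl}-3,5,7-trihydroxychroman-4-one
Conditions: H2 (1 atm), 10% Pd/C, EtOAc/MeOH, rt
Reagents that add atoms: none
Why: Hydrogenolysis of the six aryl benzyl ethers, which cleave much faster than the cyclic benzylic C2–O1 ethers and the chelated aryl ketones, so that all stereocentres are kept.

Compound list
1 | 3-bromo-4-hydroxybenzaldehyde | O=Cc1ccc(O)c(Br)c1 | starting material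
2 | 4-(benzyloxy)-3-bromobenzaldehyde | O=Cc1ccc(OCc2ccccc2)c(Br)c1 | intermediate
3 | 5-fluorobenzene-1,3-diol | Oc1cc(O)cc(F)c1 | starting material
4 | 1-(2-fluoro-4,6-dihydroxyphenyl)ethan-1-one | CC(=O)c1c(O)cc(O)cc1F | intermediate
5 | 1-[2,4-bis(benzyloxy)-6-fluorophenyl]ethan-1-one | CC(=O)c1c(OCc2ccccc2)cc(OCc2ccccc2)cc1F | intermediate
6 | {1-[2,4-bis(benzyloxy)-6-fluorophenyl]ethenyl}oxy(trimethyl)silane | C=C(O[Si](C)(C)C)c1c(OCc2ccccc2)cc(OCc2ccccc2)cc1F | intermediate
7 | (3S)-3-[4-(benzyloxy)-3-bromophenyl]-1-[2,4-bis(benzyloxy)-6-fluorophenyl]-3-[(trimethylsilyl)oxy]propan-1-one (silyl aldol) | O=C(C[C@@H](c1ccc(OCc2ccccc2)c(Br)c1)O[Si](C)(C)C)c1c(OCc2ccccc2)cc(OCc2ccccc2)cc1F | intermediate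
8 | (2S)-5,7-bis(benzyloxy)-2-[4-(benzyloxy)-3-bromophenyl]chroman-4-one | O=C1C[C@@H](c2ccc(OCc3ccccc3)c(Br)c2)Oc2cc(OCc3ccccc3)cc(OCc3ccccc3)c21 | intermediate
9 | (2S)-5,7-bis(benzyloxy)-2-[4-(benzyloxy)-3-bromophenyl]-4-[(trimethylsilyl)oxy]-2H-chromene | C[Si](C)(C)OC1=C[C@@H](c2ccc(OCc3ccccc3)c(Br)c2)Oc2cc(OCc3ccccc3)cc(OCc3ccccc3)c21 | intermediate
10 | 3,4-epoxide of 9 (5,7-bis(benzyloxy)-2-[4-(benzyloxy)-3-bromophenyl]-3,4-epoxy-4-[(trimethylsilyl)oxy]chromane, oxirane oxygen trans to the C2 aryl group, C2 arranged as in 9) | C[Si](C)(C)O[C@@]12O[C@@H]1[C@@H](c1ccc(OCc3ccccc3)c(Br)c1)Oc1cc(OCc3ccccc3)cc(OCc3ccccc3)c12 | intermediate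
11 | (2R,3R)-5,7-bis(benzyloxy)-2-[4-(benzyloxy)-3-bromophenyl]-3-hydroxychroman-4-one | O=C1[C@H](O)[C@@H](c2ccc(OCc3ccccc3)c(Br)c2)Oc2cc(OCc3ccccc3)cc(OCc3ccccc3)c21 | intermediate
12 | (2S)-5,7-bis(benzyloxy)-2-[4-(benzyloxy)-3-(4,4,5,5-tetramethyl-1,3,2-dioxaborolan-2-yl)phenyl]chroman-4-one | O=C1C[C@@H](c2ccc(OCc3ccccc3)c(B3OC(C)(C)C(C)(C)O3)c2)Oc2cc(OCc3ccccc3)cc(OCc3ccccc3)c21 | intermediate
13 | hexa-O-benzyl ether of the target: (2R,3R)-5,7-bis(benzyloxy)-2-{6,6'-bis(benzyloxy)-3'-[(2S)-5,7-bis(benzyloxy)-4-oxochroman-2-yl]biphenyl-3-yl}-3-hydroxychroman-4-one | O=C1C[C@@H](c2ccc(OCc3ccccc3)c(-c3cc([C@H]4Oc5cc(OCc6ccccc6)cc(OCc6ccccc6)c5C(=O)[C@@H]4O)ccc3OCc3ccccc3)c2)Oc2cc(OCc3ccccc3)cc(OCc3ccccc3)c21 | intermediate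
14 | (2R,3R)-2-{6,6'-dihydroxy-3'-[(2S)-5,7-dihydroxy-4-oxochroman-2-yl]biphenyl-3-yl}-3,5,7-trihydroxychroman-4-one ((2S)-naringenin joined through C3' to C3' of (2R,3R)-aromadendrin) | O=C1C[C@@H](c2ccc(O)c(-c3cc([C@H]4Oc5cc(O)cc(O)c5C(=O)[C@@H]4O)ccc3O)c2)Oc2cc(O)cc(O)c21 | target

Total step count: 10. Longest linear sequence: 8 steps (steps 2, 3, 4, 5, 6, 7, 9 and 10, from 3 to 14).

Steps most likely to fail

Step 5. At the alkoxide stage retro-aldol cleavage followed by unselective re-addition could erode the enantiomeric purity, E1cB loss of silanolate could divert material to a 2'-fluorochalcone, and the two alkoxy donors on ring A could slow the SNAr. The fallback sets out from 2 and comes back at 8. Commercial 2,4,6-trihydroxyacetophenone would be benzylated twice (BnBr, K2CO3, DMF) to 1-[2,4-bis(benzyloxy)-6-hydroxyphenyl]ethan-1-one F1. Claisen–Schmidt condensation of F1 with 2 (KOH, EtOH/THF, rt) would give (E)-3-[4-(benzyloxy)-3-bromophenyl]-1-[2,4-bis(benzyloxy)-6-hydroxyphenyl]prop-2-en-1-one F2. Oxa-Michael cyclisation (NaOAc, EtOH, reflux) would give the racemic flavanone rac-5,7-bis(benzyloxy)-2-[4-(benzyloxy)-3-bromophenyl]chroman-4-one F3. Preparative HPLC on an amylose tris(3,5-dimethylphenylcarbamate) phase would then deliver the (S)-enantiomer 8.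

Step 7. The enol silane could be epoxidised with incomplete facial selectivity, DMDO could attack the electron-rich ring A or a benzylic position, and acid could open ring C during work-up, each of which would cost the C2 or C3 configuration. The fallback sets out from 2 and comes back at 11. The ketone 1-[2,4-bis(benzyloxy)-6-hydroxyphenyl]ethan-1-one F1 (made as in the fallback to step 5) would be protected (MOMCl, NaH, DMF) as 1-[2,4-bis(benzyloxy)-6-(methoxymethoxy)phenyl]ethan-1-one F4. Claisen–Schmidt condensation with 2 (KOH, EtOH/THF) would give (E)-3-[4-(benzyloxy)-3-bromophenyl]-1-[2,4-bis(benzyloxy)-6-(methoxymethoxy)phenyl]prop-2-en-1-one F5. Juliá–Colonna epoxidation (poly-L-leucine, urea–H2O2, DBU, THF) would give the (2R,3S)-epoxy ketone [(2R,3S)-3-[4-(benzyloxy)-3-bromophenyl]oxiran-2-yl][2,4-bis(benzyloxy)-6-(methoxymethoxy)phenyl]methanone F6. HCl in MeOH/THF at 50 °C would remove the MOM group, and the freed phenol would open the epoxide at the benzylic carbon with inversion to give the trans-dihydroflavonol 11.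

Step 9. Transmetalation between two ortho-alkoxy partners could be slow enough for protodeboronation of 12 to compete, and prolonged contact with aqueous phosphate could epimerise or rearrange the α-ketol of 11 or open ring C of either half. The fallback sets out from 8 and comes back at 13. Stannylation of 8 (Me3SnSnMe3, Pd(PPh3)4, toluene, 100 °C) would give (2S)-5,7-bis(benzyloxy)-2-[4-(benzyloxy)-3-(trimethylstannyl)phenyl]chroman-4-one F7. A base-free Stille coupling of F7 with 11 (Pd(P(t-Bu)3)2, CuI, DMF, 50 °C) would then give 13.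

Further compounds
F1 | step 5 | 1-[2,4-bis(benzyloxy)-6-hydroxyphenyl]ethan-1-one | CC(=O)c1c(O)cc(OCc2ccccc2)cc1OCc1ccccc1
F2 | step 5 | (E)-3-[4-(benzyloxy)-3-bromophenyl]-1-[2,4-bis(benzyloxy)-6-hydroxyphenyl]prop-2-en-1-one | O=C(/C=C/c1ccc(OCc2ccccc2)c(Br)c1)c1c(O)cc(OCc2ccccc2)cc1OCc1ccccc1
F3 | step 5 | rac-5,7-bis(benzyloxy)-2-[4-(benzyloxy)-3-bromophenyl]chroman-4-one | O=C1CC(c2ccc(OCc3ccccc3)c(Br)c2)Oc2cc(OCc3ccccc3)cc(OCc3ccccc3)c21
F4 | step 7 | 1-[2,4-bis(benzyloxy)-6-(methoxymethoxy)phenyl]ethan-1-one | CC(=O)c1c(OCOC)cc(OCc2ccccc2)cc1OCc1ccccc1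
F5 | step 7 | (E)-3-[4-(benzyloxy)-3-bromophenyl]-1-[2,4-bis(benzyloxy)-6-(methoxymethoxy)phenyl]prop-2-en-1-one | O=C(/C=C/c1ccc(OCc2ccccc2)c(Br)c1)c1c(OCOC)cc(OCc2ccccc2)cc1OCc1ccccc1
F6 | step 7 | [(2R,3S)-3-[4-(benzyloxy)-3-bromophenyl]oxiran-2-yl][2,4-bis(benzyloxy)-6-(methoxymethoxy)phenyl]methanone | O=C([C@@H]1O[C@H]1c1ccc(OCc2ccccc2)c(Br)c1)c1c(OCOC)cc(OCc2ccccc2)cc1OCc1ccccc1
F7 | step 9 | (2S)-5,7-bis(benzyloxy)-2-[4-(benzyloxy)-3-(trimethylstannyl)phenyl]chroman-4-one | O=C1C[C@@H](c2ccc(OCc3ccccc3)c([Sn](C)(C)C)c2)Oc2cc(OCc3ccccc3)cc(OCc3ccccc3)c21
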